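The blue run holds half the coupling partner of the violet run, yet at 2.6 min the two have turned about the same share of their substrate: 8.00% against 7.83%.

in all of them: free catalyst 0.0120 M

| charge | substrate | coupling partner | time |
|---|---|---|---|
| violet | 0.600 M | 0.720 M |  |
| red | 0.360 M | 0.480 M |  |
| amber | 0.900 M | 0.720 M |  |
| blue | 0.600 M | 0.360 M |  |
| grey | 0.600 M | 0.210 M | 18 min |

| run | time / min | [target] / M |
|---|---|---|
| violet run | 2.6 | 0.047 |
| violet run | 5.1 | 0.091 |
| violet run | 7.7 | 0.128 |
| violet run | 10 | 0.155 |
| violet run | 13 | 0.186 |
| violet run | 15 | 0.210 |
| violet run | 18 | 0.228 |
| red run | 2.6 | 0.042 |
| red run | 5.1 | 0.075 |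
| red run | 7.7 | 0.107 |
| red run | 10 | 0.137 |
| red run | 13 | 0.164 |
| red run | 15 | 0.182 |
| red run | 18 | 0.198 |
| amber run | 2.6 | 0.050 |
| amber run | 5.1 | 0.097 |
| amber run | 7.7 | 0.146 |
| amber run | 10 | 0.181 |
| amber run | 13 | 0.223 |
| amber run | 15 | 0.249 |
| amber run | 18 | 0.282 |
| blue run | 2.6 | 0.048 |
| blue run | 5.1 | 0.099 |
| blue run | 7.7 | 0.135 |
| blue run | 10 | 0.177 |
| blue run | 13 | 0.218 |
| blue run | 15 | 0.243 |
| blue run | 18 | 0.284 |

(scatter of a reading: 0.003 M)

* apparent order in [coupling partner] of the starting rate, round the charge of the violet run (the rate where two percent of its substrate have turned into target)
* apparent order in [substrate] of the starting rate, round the charge of the violet run (the rate where two percent of its substrate have turned into target) (one fixed amount of target, the same in the runs compared)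
* the red run starts with 0.240 M less of substrate and of coupling partner than the violet run, and with no target. Compared where both hold the same amount of substrate, once fifteen percent of what the red run was charged with has turned into target, is the red run faster, slower or alike (within a tenth)?
* target in the grey run at 18 min, as a share of the substrate charged

- Overall: substrate + coupling partner -> target, with free catalyst as catalyst.
- Constant volume, constant temperature.
- Bound and free are read together.
- An order is taken over about fifteen percent of the charge, up and down.

The contradiction is plain. The early rate barely notices the coupling partner, yet each target takes up one coupling partner. In the grey run the coupling partner is therefore the limiting reagent, and its charge is 35.0% of the substrate. Target in the grey run can't pass that share. The question is whether the grey run gets there within 18 min.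

The blue run serves as guide, with the same substrate as the grey run and more coupling partner. Over its full 18 min, the blue run turned 0.0263 min⁻¹ of its substrate charge. That pace puts the end of the grey run's coupling partner at 13.3 min. Going round again, the blue reading nearest that time, at 13 min, gives a pace of 0.0279 min⁻¹. The time becomes 12.5 min, and the nearest reading stays the same, so the round closes.

This is the running-out time: the coupling partner's share of the substrate charge, divided by the pace of target formation up to that moment. It falls 5.50 min before the time asked. The low end looks safe as far as the blue run reaches, though the grey run has to go lower. At 18 min the blue run has coupling partner equal to 12.7% of its substrate charge, and its last readings still show 0.0228 min⁻¹. My reckoning for the grey run is therefore the cap, 35.0%.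

The forecast gave −0.05 and 0.15 for the orders in coupling partner and substrate, faster for the red run, and 34% for the grey run, below that cap, holding that “partner binds tightly”.

The flask gives orders of −0.027 in coupling partner and 0.20 in substrate, the red run faster by a ratio of 3.7, and 35.0% in the grey run.

    free catalyst + substrate → catalyst-substrate complex (18.42 M⁻¹ min⁻¹)
    catalyst-substrate complex + coupling partner → loaded catalyst (268.8 M⁻¹ min⁻¹)
    loaded catalyst → target + free catalyst (3.954 min⁻¹)
    free catalyst + coupling partner → spent catalyst + coupling partner (0.4518 M⁻¹ min⁻¹)
    free catalyst + substrate ⇌ idle catalyst-substrate complex, settled at all times (4.230 M⁻¹)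

The step from free catalyst to spent catalyst makes no difference to the grey run at 18 min. The grey value matches the coupling partner's share, and the reckoned running-out time of 12.5 min lies inside the 18 min asked. In the blue run, the same division for half of the substrate charge gives 17.9 min, and the blue run reaches that share at 19.2 min.

Readings and results are simulated from invented constants, noise included.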